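**Retrosynthetic overview** (drimane numbering: ring A = C1–C5 and C10, ring B = C5–C10)
1. The (2E,4E,6E)-trienoate is unmasked last by HWE olefination of a 6-O-phosphonoacetate with sorbaldehyde; the cis-8β,9β-diacid comes from α-face hydrogenation of a Δ8 maleic anhydride, made by carbonylation of the enol triflate of an 8-oxo-11-ester.
2. Key disconnection: the dioxinone-fused decalin 13 is made in one operation from monocyclic epoxide 11, a (1,2,2-trimethylcyclopentyl)-substituted trans-epoxide tethered to a dioxinone.
3. Enabling feature: ring-fusion carbon C5 lies between the quaternary carbons C4 (CMe2) and C10 (C–CH3); in 11 these two are bonded to each other in a five-membered ring (C10, C1, C2, C3, C4) and C5 is an exocyclic epoxide carbon on C10, so a 1,2-shift of C4 from C10 to C5 creates ring A and a C10 cation at once.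
4. Ring order: cyclopentane (bought) → ring A by one-carbon ring expansion and ring B by C9–C10 closure in the same step → temporary dioxinone and anhydride rings, both opened later.
5. Epoxide 11 comes from 2,2-dimethylcyclopentanone by two one-carbon homologations and a methylation, catalytic α-chlorination (sets C5), vinylogous aldol with 2,2,6-trimethyl-1,3-dioxin-4-one (sets C6) and epoxide closure.

Key step: step 7

Remark: compounds 3–6 are racemic and 7, 10 and 11 are carried as both epimers at the ring quaternary carbon, because this centre becomes the planar C10 cation in step 7 and is set anew there; C11 and C12 are the carboxyl carbons on C9 and C8.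

Step 1
Reactants: 1 2,2-dimethylcyclopentan-1-one
Product: 3 2,2-dimethylcyclopentane-1-carbaldehyde (racemic), via enol ether 2 (not isolated)
Conditions: Ph3P(Cl)CH2OMe, KOtBu, THF, 0 °C to rt; then 2 M HCl, THF, rt
Reagents that add atoms: (methoxymethyl)triphenylphosphonium chloride COC[P+](c1ccccc1)(c1ccccc1)c1ccccc1.[Cl-]; water O
Why: Wittig methoxymethylenation of the ketone and acid hydrolysis of the enol ether (one-carbon homologation) should give the aldehyde, whose new CH centre is formed racemic.

Step 2
Reactants: 3 2,2-dimethylcyclopentane-1-carbaldehyde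
Product: 4 1,2,2-trimethylcyclopentane-1-carbaldehyde (racemic)
Conditions: KOtBu, MeI, THF, 0 °C to rt
Reagents that add atoms: iodomethane CI
Why: C-methylation of the potassium enolate of an α-branched aldehyde should give the α-quaternary aldehyde, racemic at a centre that step 7 erases.

Step 3
Reactants: 4 1,2,2-trimethylcyclopentane-1-carbaldehyde
Product: 6 2-(1,2,2-trimethylcyclopentyl)acetaldehyde (racemic), via enol ether 5 (not isolated)
Conditions: Ph3P(Cl)CH2OMe, KOtBu, THF, 0 °C to rt; then 2 M HCl, THF, rt
Reagents that add atoms: (methoxymethyl)triphenylphosphonium chloride COC[P+](c1ccccc1)(c1ccccc1)c1ccccc1.[Cl-]; water O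
Why: a second Wittig methoxymethylenation and enol ether hydrolysis homologates the pivalaldehyde-type aldehyde by one carbon without creating a stereocentre.

Step 4
Reactants: 6 2-(1,2,2-trimethylcyclopentyl)acetaldehyde
Product: 7 (2S)-2-chloro-2-(1,2,2-trimethylcyclopentyl)acetaldehyde (both epimers at the ring quaternary carbon)
Conditions: NCS, trans-2,5-diphenylpyrrolidine (10 mol %, the enantiomer that gives the 2S chloride), CH2Cl2, −20 °C to rt; used crude
Reagents that add atoms: N-chlorosuccinimide O=C1CCC(=O)N1Cl
Why: enamine-catalysed α-chlorination of the aldehyde should set the C–Cl centre (future C5) under catalyst control, since the C2-symmetric amine shields one enamine face.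

Step 5
Reactants: 7 (2S)-2-chloro-2-(1,2,2-trimethylcyclopentyl)acetaldehyde; 8 2,2,6-trimethyl-4H-1,3-dioxin-4-one
Product: 10 6-[(2R,3S)-3-chloro-2-hydroxy-3-(1,2,2-trimethylcyclopentyl)propyl]-2,2-dimethyl-4H-1,3-dioxin-4-one, via lithium dienolate 9 (not isolated)
Conditions: LDA, THF, −78 °C, 8; then 7, −78 °C; aq. NH4Cl
Reagents that add atoms: none
Why: γ-selective vinylogous aldol addition of the dioxinone dienolate to the α-chloro aldehyde should set the carbinol centre (future C6) anti to the C–Cl bond by Cornforth/Felkin–Anh control.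

Step 6
Reactants: 10 the anti-chlorohydrin
Product: 11 2,2-dimethyl-6-{[(2R,3R)-3-(1,2,2-trimethylcyclopentyl)oxiran-2-yl]methyl}-4H-1,3-dioxin-4-one
Conditions: Cs2CO3, MeCN, rt to 40 °C
Reagents that add atoms: none
Why: intramolecular Williamson closure (3-exo-tet) with inversion at the chlorine-bearing carbon should turn the anti-chlorohydrin into the trans-epoxide, and carbonate in an aprotic solvent spares the dioxinone.

Step 7
Reactants: 11 the trans-epoxide
Product: 13 (4bS,8aS,9R)-9-hydroxy-2,2,4b,8,8-pentamethyl-4b,5,6,7,8,8a,9,10-octahydro-4H-naphtho[2,1-d][1,3]dioxin-4-one, via tertiary C10 cation 12 (not isolated)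
Conditions: Sc(OTf)3 (20 mol %), 4 Å MS, CH2Cl2 (0.01 M), −40 to 0 °C
Reagents that add atoms: none
Why: Proposed new method: Sc(OTf)3 activates the epoxide, and the C5–O bond should break only with help from the antiperiplanar C10–C4 σ bond, so that the CMe2 carbon C4 shifts from C10 to C5 with inversion at C5 (Wagner–Meerwein shift of a cyclopentylcarbinyl system, driven by release of the strain between two adjacent quaternary ring carbons and by the secondary-to-tertiary change), which makes ring A from the five-membered ring and leaves tertiary cation 12 at C10. The closest known reaction types are epoxide-initiated cation–olefin cyclisations, the acid cyclisation of monocyclic 2-alkyl-1,3,3-trimethylcyclohexyl (cyclogeranyl-type) cations to trans-fused drimanes and dioxinone-terminated Prins cyclisations. Ring A is closed by the 1,2-alkyl shift itself (one-carbon ring expansion, 5 to 6), and ring B by a 6-endo-trig attack of the nucleophilic dioxinone carbon (future C9) on C10 through a chair, after which loss of the C9 proton restores the dioxinone and turns the catalyst over. C5 is set by the stereospecific inversion at the epoxide carbon, C6 is carried over unchanged from the epoxide (it ends axial, 6β), and C10 is set by the chair closure that gives the trans-decalin, as in the known cyclisations of such monocyclic cations; the old ring quaternary centre is erased in 12, so both epimers of 11 converge. The step needs the alkyl shift to beat the Meinwald hydride shift from C6, which is secured because only the C10–C4 bond can lie anti to the breaking C–O bond of the intact epoxide whereas a hydride shift would require a free secondary neopentyl cation; it needs C4 and not C1 or CH3 to migrate, which the higher migratory aptitude of the quaternary carbon and the strain release secure; and it needs C9–C10 bonding rather than direct attack of the tether on the epoxide, which would be a disfavoured 5-endo or 4-exo opening.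

Step 8
Reactants: 13 the dioxinone-fused decalin
Product: 14 methyl (1R,4R,4aS,8aS)-4-hydroxy-5,5,8a-trimethyl-2-oxodecahydronaphthalene-1-carboxylate
Conditions: MeOH (10 equiv), toluene, 110 °C, sealed tube
Reagents that add atoms: methanol CO
Why: thermal retro-[4+2] of the dioxinone to an acylketene and its capture by methanol should give the β-keto ester, whose C9 ester settles equatorial through the enol while no other centre is touched.

Step 9
Reactants: 14 the β-keto ester
Product: 15 methyl (4R,4aS,8aS)-4-hydroxy-5,5,8a-trimethyl-2-(trifluoromethanesulfonyloxy)-3,4,4a,5,6,7,8,8a-octahydronaphthalene-1-carboxylate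
Conditions: NaH (1.05 equiv), THF, 0 °C; PhNTf2, 0 °C to rt
Reagents that add atoms: N-phenylbis(trifluoromethanesulfonimide) O=S(=O)(N(c1ccccc1)S(=O)(=O)C(F)(F)F)C(F)(F)F
Why: O-triflation of the sodium enolate of the β-keto ester should give the enol triflate, because one equivalent of base addresses only the far more acidic β-keto ester and leaves the hindered axial 6β-OH free.

Step 10
Reactants: 15 the enol triflate
Product: 17 (5R,5aS,9aS)-5-hydroxy-6,6,9a-trimethyl-4,5,5a,6,7,8,9,9a-octahydronaphtho[1,2-c]furan-1,3-dione, via maleic half-ester 16 (not isolated)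
Conditions: Pd(OAc)2 (5 mol %), dppf, CO (1 atm), Et3N, DMF/H2O 10:1, 70 °C; then 1 M HCl work-up, toluene, 4 Å MS, 40 °C
Reagents that add atoms: carbon monoxide [C-]#[O+]; water O
Why: Pd-catalysed hydroxycarbonylation of the vinyl triflate gives a dialkylmaleic half-ester that should close to the anhydride with loss of methanol on acidification (intramolecular acyl substitution), while the 6β-OH cannot lactonise onto C12 because C8 is sp2 and the lactone would hold a bridgehead alkene.

Step 11
Reactants: 17 the Δ8 anhydride; 18 2-(diethoxyphosphoryl)acetic acid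
Product: 19 (5R,5aS,9aS)-6,6,9a-trimethyl-1,3-dioxo-1,3,4,5,5a,6,7,8,9,9a-decahydronaphtho[1,2-c]furan-5-yl 2-(diethoxyphosphoryl)acetate
Conditions: DCC, DMAP (cat.), CH2Cl2, rt
Reagents that add atoms: none
Why: carbodiimide (Steglich-type) esterification through the ketene-like activated phosphonoacetic acid should acylate even the hindered axial 6β-OH, and the phosphonoacetate both masks the trienoate for the coming hydrogenation and blocks O6 from attacking the saturated anhydride.

Step 12
Reactants: 19 the phosphonoacetate
Product: 20 (3aS,5R,5aS,9aS,9bS)-6,6,9a-trimethyl-1,3-dioxododecahydronaphtho[1,2-c]furan-5-yl 2-(diethoxyphosphoryl)acetate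
Conditions: H2 (60 bar), 10% Pd/C, EtOAc, 50 °C
Reagents that add atoms: none
Why: heterogeneous hydrogenation of the tetrasubstituted maleic anhydride (as for tetrahydrophthalic anhydride) should add H2 cis from the α face, opposite the axial C10 methyl and the axial 6β-acyloxy group, which sets C8 and C9 as the cis-β,β-anhydride.

Step 13
Reactants: 20 the saturated anhydride
Product: 21 (1S,2S,4R,4aS,8aS)-4-{[2-(diethoxyphosphoryl)acetyl]oxy}-5,5,8a-trimethyldecahydronaphthalene-1,2-dicarboxylic acid
Conditions: H2O/THF 1:3, 2,6-lutidine (cat.), 40 °C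
Reagents that add atoms: water O
Why: near-neutral hydrolysis of the cyclic anhydride should give the cis-diacid without epimerising C8 or C9, and it is done before the olefination because an anhydride would acylate the phosphonate anion.

Step 14
Reactants: 21 the diacid phosphonate; 22 (2E,4E)-hexa-2,4-dienal
Product: 23 (1S,2S,4R,4aS,8aS)-5,5,8a-trimethyl-4-[(2E,4E,6E)-octa-2,4,6-trienoyloxy]decahydronaphthalene-1,2-dicarboxylic acid (CNP0462207.1)
Conditions: LiCl, DBU (3.5 equiv), MeCN, 0 °C to rt; then 1 M HCl
Reagents that add atoms: none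
Why: Horner–Wadsworth–Emmons olefination under Masamune–Roush conditions, with extra base to cover the two acids, should form the new 2E double bond of the trienoate, and the carboxylate α-centres do not epimerise.

**Compound list**
1 | 2,2-dimethylcyclopentan-1-one | CC1(C)CCCC1=O | starting material
2 | 1-(methoxymethylidene)-2,2-dimethylcyclopentane (E/Z) | COC=C1CCCC1(C)C | intermediate
3 | 2,2-dimethylcyclopentane-1-carbaldehyde (racemic) | CC1(C)CCCC1C=O | intermediate
4 | 1,2,2-trimethylcyclopentane-1-carbaldehyde (racemic) | CC1(C)CCCC1(C)C=O | intermediate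
5 | 1-(2-methoxyethenyl)-1,2,2-trimethylcyclopentane (racemic, E/Z) | COC=CC1(C)CCCC1(C)C | intermediate
6 | 2-(1,2,2-trimethylcyclopentyl)acetaldehyde (racemic) | CC1(C)CCCC1(C)CC=O | intermediate
7 | (2S)-2-chloro-2-(1,2,2-trimethylcyclopentyl)acetaldehyde (both epimers at the ring quaternary carbon) | CC1(C)CCCC1(C)[C@H](Cl)C=O | intermediate
8 | 2,2,6-trimethyl-4H-1,3-dioxin-4-one | CC1=CC(=O)OC(C)(C)O1 | starting material
9 | lithium 2,2-dimethyl-6-methylidene-6H-1,3-dioxin-4-olate | [Li+].[O-]C1=CC(=C)OC(C)(C)O1 | intermediate
10 | 6-[(2R,3S)-3-chloro-2-hydroxy-3-(1,2,2-trimethylcyclopentyl)propyl]-2,2-dimethyl-4H-1,3-dioxin-4-one (both epimers at the ring quaternary carbon) | CC1(C)CCCC1(C)[C@H](Cl)[C@H](O)CC2=CC(=O)OC(C)(C)O2 | intermediate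
11 | 2,2-dimethyl-6-{[(2R,3R)-3-(1,2,2-trimethylcyclopentyl)oxiran-2-yl]methyl}-4H-1,3-dioxin-4-one (both epimers at the ring quaternary carbon) | CC1(C)CCCC1(C)[C@H]2O[C@@H]2CC3=CC(=O)OC(C)(C)O3 | intermediate
12 | 2-[(1R)-2-(2,2-dimethyl-4-oxo-4H-1,3-dioxin-6-yl)-1-hydroxyethyl]-1,3,3-trimethylcyclohexan-1-ylium, C5 configured as in 13 (drawn as the free alcohol; scandium-bound in the flask) | C[C+]1CCCC(C)(C)[C@@H]1[C@H](O)CC2=CC(=O)OC(C)(C)O2 | intermediate
13 | (4bS,8aS,9R)-9-hydroxy-2,2,4b,8,8-pentamethyl-4b,5,6,7,8,8a,9,10-octahydro-4H-naphtho[2,1-d][1,3]dioxin-4-one (dioxinone fused at C8–C9 of ring B, ring O on C8, C=O carbon on C9) | O[C@@H]1CC2=C(C(=O)OC(C)(C)O2)[C@@]3(C)CCCC(C)(C)[C@H]13 | intermediate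
14 | methyl (1R,4R,4aS,8aS)-4-hydroxy-5,5,8a-trimethyl-2-oxodecahydronaphthalene-1-carboxylate | O[C@@H]1CC(=O)[C@H](C(=O)OC)[C@@]2(C)CCCC(C)(C)[C@H]12 | intermediate
15 | methyl (4R,4aS,8aS)-4-hydroxy-5,5,8a-trimethyl-2-(trifluoromethanesulfonyloxy)-3,4,4a,5,6,7,8,8a-octahydronaphthalene-1-carboxylate | O[C@@H]1CC(OS(=O)(=O)C(F)(F)F)=C(C(=O)OC)[C@@]2(C)CCCC(C)(C)[C@H]12 | intermediate
16 | (4R,4aS,8aS)-4-hydroxy-1-(methoxycarbonyl)-5,5,8a-trimethyl-3,4,4a,5,6,7,8,8a-octahydronaphthalene-2-carboxylic acid | O[C@@H]1CC(C(=O)O)=C(C(=O)OC)[C@@]2(C)CCCC(C)(C)[C@H]12 | intermediate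
17 | (5R,5aS,9aS)-5-hydroxy-6,6,9a-trimethyl-4,5,5a,6,7,8,9,9a-octahydronaphtho[1,2-c]furan-1,3-dione | O[C@@H]1CC2=C(C(=O)OC2=O)[C@@]3(C)CCCC(C)(C)[C@H]13 | intermediate
18 | 2-(diethoxyphosphoryl)acetic acid | CCOP(=O)(OCC)CC(=O)O | starting material
19 | (5R,5aS,9aS)-6,6,9a-trimethyl-1,3-dioxo-1,3,4,5,5a,6,7,8,9,9a-decahydronaphtho[1,2-c]furan-5-yl 2-(diethoxyphosphoryl)acetate | CCOP(=O)(OCC)CC(=O)O[C@@H]1CC2=C(C(=O)OC2=O)[C@@]3(C)CCCC(C)(C)[C@H]13 | intermediate
20 | (3aS,5R,5aS,9aS,9bS)-6,6,9a-trimethyl-1,3-dioxododecahydronaphtho[1,2-c]furan-5-yl 2-(diethoxyphosphoryl)acetate | CCOP(=O)(OCC)CC(=O)O[C@@H]1C[C@H]2[C@H](C(=O)OC2=O)[C@@]3(C)CCCC(C)(C)[C@H]13 | intermediate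
21 | (1S,2S,4R,4aS,8aS)-4-{[2-(diethoxyphosphoryl)acetyl]oxy}-5,5,8a-trimethyldecahydronaphthalene-1,2-dicarboxylic acid | CCOP(=O)(OCC)CC(=O)O[C@@H]1C[C@H](C(=O)O)[C@H](C(=O)O)[C@@]2(C)CCCC(C)(C)[C@H]12 | intermediate
22 | (2E,4E)-hexa-2,4-dienal | C/C=C/C=C/C=O | starting material
23 | (1S,2S,4R,4aS,8aS)-5,5,8a-trimethyl-4-[(2E,4E,6E)-octa-2,4,6-trienoyloxy]decahydronaphthalene-1,2-dicarboxylic acid | C/C=C/C=C/C=C/C(=O)O[C@@H]1C[C@H](C(=O)O)[C@H](C(=O)O)[C@@]2(C)CCCC(C)(C)[C@H]12 | target

Total step count: 14. Longest linear sequence: 14 steps (1 to 23).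

**Steps most likely to fail**

Step 7 (Proposed new method). The C10 cation may lose a proton, or a hydride shift may intervene, before the dioxinone closes ring B, or the closure may show poor facial selectivity. The fallback splits the cascade into isolated stages of known type; it sets out from 11 and comes back at 14. The Lewis acid opening is run with a hindered pyridine base (2,6-di-tert-butyl-4-methylpyridine) so that the ring-expanded cation is deliberately discharged by loss of a methyl proton, the usual fate of terpene epoxides flanked by a quaternary carbon, to give the exocyclic alkene F1. Silylation (TBSOTf, 2,6-lutidine) should give the silyl ether F2, and thermolysis in methanol/toluene at 110 °C the methyl β-keto ester F3. SnCl4 in CH2Cl2, the established cyclisation of olefinic β-keto esters, protonates the 1,1-disubstituted alkene and alkylates the keto ester carbon through a chair, which should give the trans-fused bicyclic silyl ether F4. HF·pyridine then frees the 6β-OH and gives 14.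

Step 6. Displacement at the neopentyl-type C–Cl carbon may be slow, so that base-induced retro-aldol cleavage or vinylogous β-elimination of the epoxide competes; upstream, catalyst control in step 4 next to the racemic quaternary carbon may be incomplete. The fallback replaces halohydrin closure by reagent-controlled epoxidation of an alkene; it sets out from 6 and comes back at 11. Knoevenagel–Doebner condensation with malonic acid under deconjugating conditions (piperidinium acetate, DMSO, 100 °C) should give the (E)-β,γ-unsaturated acid F5. DCC/DMAP coupling with Meldrum's acid gives the acyl Meldrum's acid F6, and heating in toluene with acetone gives the (E)-alkenyl dioxinone F7. Shi epoxidation of the trans-disubstituted alkene (D-fructose-derived ketone, Oxone, buffered MeCN/dimethoxymethane/water, 0 °C) should then give the (R,R)-epoxide 11.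

Step 12. The tetrasubstituted C8=C9 bond, flanked by the quaternary C10, may resist surface hydrogenation or take up hydrogen with too little preference for the α face. The fallback goes from 19 straight to 20 by dissolving-metal reduction (Zn dust, AcOH, 60 °C), a stepwise electron transfer/protonation known for tetrasubstituted maleic anhydrides, in which both protons reach the zinc enolates from the open α face; it makes no new compound (F0).

**Further compounds**
F1 | step 7 | 6-{(2R)-2-[(1S)-2,2-dimethyl-6-methylidenecyclohexyl]-2-hydroxyethyl}-2,2-dimethyl-4H-1,3-dioxin-4-one | C=C1CCCC(C)(C)[C@@H]1[C@H](O)CC2=CC(=O)OC(C)(C)O2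
F2 | step 7 | 6-{(2R)-2-[(tert-butyldimethylsilyl)oxy]-2-[(1S)-2,2-dimethyl-6-methylidenecyclohexyl]ethyl}-2,2-dimethyl-4H-1,3-dioxin-4-one | C=C1CCCC(C)(C)[C@@H]1[C@H](O[Si](C)(C)C(C)(C)C)CC2=CC(=O)OC(C)(C)O2
F3 | step 7 | methyl (5R)-5-[(tert-butyldimethylsilyl)oxy]-5-[(1S)-2,2-dimethyl-6-methylidenecyclohexyl]-3-oxopentanoate | C=C1CCCC(C)(C)[C@@H]1[C@H](O[Si](C)(C)C(C)(C)C)CC(=O)CC(=O)OC
F4 | step 7 | methyl (1R,4R,4aS,8aS)-4-[(tert-butyldimethylsilyl)oxy]-5,5,8a-trimethyl-2-oxodecahydronaphthalene-1-carboxylate | CC(C)(C)[Si](C)(C)O[C@@H]1CC(=O)[C@H](C(=O)OC)[C@@]2(C)CCCC(C)(C)[C@H]12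
F5 | step 6 | (3E)-4-(1,2,2-trimethylcyclopentyl)but-3-enoic acid (racemic) | OC(=O)C/C=C/C1(C)CCCC1(C)C
F6 | step 6 | 2,2-dimethyl-5-[(3E)-4-(1,2,2-trimethylcyclopentyl)but-3-enoyl]-1,3-dioxane-4,6-dione (racemic) | CC1(C)OC(=O)C(C(=O)C/C=C/C2(C)CCCC2(C)C)C(=O)O1
F7 | step 6 | 2,2-dimethyl-6-[(2E)-3-(1,2,2-trimethylcyclopentyl)prop-2-en-1-yl]-4H-1,3-dioxin-4-one (racemic) | CC1(C)OC(=O)C=C(C/C=C/C2(C)CCCC2(C)C)O1
F0 | step 12 | none | none
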